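The route rests on dismantling ring B into three pieces: a chromium alkoxycarbene on the enol-ether carbon of a tartrate-derived glycal (ring F), the terminal alkyne of a 3-ethynylchromone carrying rings A, C and E, and one CO ligand. The feature used is the substitution of ring B: five substituents, the oxygens on C2' and C5' para to each other and the C3'–C4' bond fused to ring F. A Dötz benzannulation builds exactly this in one operation, forming C5'–C6', C1'–C2' and C2'–C3', closing ring B and placing both oxygens while leaving the two stereocentres alone. Dehydrogenative furan closure and one fluoride treatment finish the synthesis.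

Key step: step 15

Numbering: chromone O1, C2, C3, C4, C4a–C8a; ring B C1'–C6' with the furan oxygen on C2'; ring E on O7/C8; ring F runs C4', O, C2''', C3''', C4''', C3'. The target is the (3'''R,4'''S) trans-diol. TBS = tert-butyldimethylsilyl.

Remark on the chemistry: the C5 hydroxyl of the chromone is carried unprotected from step 11 on, on the assumption that its hydrogen bond to the C4 carbonyl keeps it inert in steps 12–16; fluoride alone then completes the synthesis and no acid touches the benzylic diol.

Step 1
Reactants: 1 dimethyl L-tartrate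
Product: 2 dimethyl (2R,3R)-2,3-bis(TBSO)butanedioate
Conditions: TBSOTf (2.4 equiv), 2,6-lutidine (3 equiv), CH2Cl2, 0 °C to rt
Reagents that add atoms: tert-butyldimethylsilyl trifluoromethanesulfonate, CC(C)(C)[Si](C)(C)OS(=O)(=O)C(F)(F)F
Why: Silyl ether protection of both secondary hydroxyls with a silyl triflate and a hindered pyridine base; the two stereocenters of L-tartrate are carried over untouched and no new one is formed.

Step 2
Reactants: 2 dimethyl (2R,3R)-2,3-bis(TBSO)butanedioate
Product: 3 methyl (2R,3R)-2,3-bis(TBSO)-4-oxobutanoate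
Conditions: iBu2AlH (1.05 equiv), toluene, −78 °C; MeOH; aq. KNaC4H4O6
Reagents that add atoms: none
Why: Ester-to-aldehyde half-reduction, in which one equivalent of hydride at −78 °C stops at the aluminium hemiacetal until work-up; the two ester groups are homotopic (C2 symmetry), so either one gives the same product, unchanged 2 is recycled and no stereocenter is touched.

Step 3
Reactants: 3 methyl (2R,3R)-2,3-bis(TBSO)-4-oxobutanoate
Product: 4 methyl (2R,3S)-2,3-bis(TBSO)pent-4-ynoate
Conditions: MeC(O)C(N2)P(O)(OMe)2 (1.3 equiv), K2CO3 (2 equiv), MeOH, 0 °C to rt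
Reagents that add atoms: dimethyl (1-diazo-2-oxopropyl)phosphonate, CC(=O)C(=[N+]=[N-])P(=O)(OC)OC
Why: Ohira–Bestmann homologation of the aldehyde to the terminal alkyne under mild carbonate base at low temperature, which should keep the α-silyloxy stereocenter intact (only its descriptor changes), while the methyl ester is degenerate toward methanolysis.

Step 4
Reactants: 4 methyl (2R,3S)-2,3-bis(TBSO)pent-4-ynoate
Product: 5 (3R,4S)-3,4-bis(TBSO)-2-methylhex-5-yn-2-ol
Conditions: MeMgBr (4 equiv), THF, −78 to 0 °C; aq. NH4Cl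
Reagents that add atoms: methylmagnesium bromide, C[Mg]Br
Why: Double Grignard addition to the ester gives the tertiary alcohol that becomes O4' and C2''' (the acetylenic C–H consumes one more equivalent and is restored on work-up); the stereocenters are not involved.

Step 5
Reactants: 5 (3R,4S)-3,4-bis(TBSO)-2-methylhex-5-yn-2-ol
Product: 6 (3R,4S)-3,4-bis(TBSO)-2,2-dimethyl-3,4-dihydro-2H-pyran
Conditions: W(CO)6 (25 mol%), Et3N, THF, hν (350 nm), 60 °C
Reagents that add atoms: none
Why: Tungsten-carbonyl-catalysed endo-cycloisomerization of a 4-pentyn-1-ol, in which photogenerated W(CO)5 turns the terminal alkyne into a vinylidene, the hydroxyl adds to its metal-bound carbon to close the six-membered ring and protonolysis releases the cyclic enol ether; both stereocenters are retained.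

Step 6
Reactants: 6 (3R,4S)-3,4-bis(TBSO)-2,2-dimethyl-3,4-dihydro-2H-pyran; 7 Cr(CO)6
Product: 10 tetramethylammonium pentacarbonyl{[(3R,4S)-3,4-bis(TBSO)-2,2-dimethyl-3,4-dihydro-2H-pyran-6-yl]carbonyl}chromate, via 6-lithio glycal 8 (not isolated), via lithium acyl chromate 9 (not isolated)
Conditions: t-BuLi (3 equiv), THF, −78 to 0 °C; Cr(CO)6, THF, −78 °C to rt; Me4NBr, H2O/CH2Cl2
Reagents that add atoms: tetramethylammonium bromide, C[N+](C)(C)C.[Br-]
Why: Lithiation of the vinylic C–H beside the ring oxygen of a glycal, then addition of the vinyllithium to a CO ligand of Cr(CO)6 (Fischer route to acylmetalates) and cation exchange to the storable ammonium salt; no stereocenter is formed.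

Step 7
Reactants: 10 tetramethylammonium acyl chromate
Product: 12 pentacarbonyl{[(3R,4S)-3,4-bis(TBSO)-2,2-dimethyl-3,4-dihydro-2H-pyran-6-yl][2-(trimethylsilyl)ethoxy]methylidene}chromium, via acetoxycarbene complex 11 (not isolated)
Conditions: CH3COBr (1.05 equiv), CH2Cl2, −40 °C; then Me3SiCH2CH2OH (1.5 equiv), −40 to 0 °C
Reagents that add atoms: 2-(trimethylsilyl)ethanol, C[Si](C)(C)CCO
Why: Acyloxy-to-alkoxy exchange of a Fischer carbene complex, where O-acylation gives an electrophilic acyloxycarbene that swaps acetate for the primary alcohol by addition–elimination at the carbene carbon; it installs a fluoride-labile ether on the later C5' oxygen and forms no stereocenter.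

Step 8
Reactants: 13 2,6-dimethoxytoluene
Product: 15 3,5-dimethoxy-4-methylphenol, via arylboronic pinacol ester 14 (not isolated)
Conditions: [Ir(OMe)(cod)]2 (1.5 mol%), 4,4'-di-tert-butyl-2,2'-bipyridine (3 mol%), B2pin2 (0.55 equiv), cyclohexane, 80 °C; then KHSO5 (as 2KHSO5·KHSO4·K2SO4), acetone/H2O, rt
Reagents that add atoms: potassium peroxymonosulfate, [K+].[O-]S(=O)(=O)OO
Why: Sterically controlled iridium-catalysed aromatic C–H borylation at the only C–H flanked by two hydrogens (para to the methyl group) and oxidation of the C–B bond give the phenol whose oxygen becomes O1; the two methoxy groups beside the methyl group stay equivalent, so the later chromone closure has no regiochemical choice.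

Step 9
Reactants: 15 3,5-dimethoxy-4-methylphenol
Product: 16 1-(6-hydroxy-2,4-dimethoxy-3-methylphenyl)ethan-1-one
Conditions: Ac2O (1.5 equiv), BF3·OEt2 (3 equiv), 70 °C; then aq. NaOAc, 60 °C
Reagents that add atoms: acetic anhydride, CC(=O)OC(C)=O
Why: BF3-mediated C-acetylation of a phloroglucinol-type phenol (O-acylation and Fries-type shift) goes to one of the two equivalent positions ortho to the free hydroxyl because the para position carries the methyl group, and the boron chelate of the product prevents a second acylation.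

Step 10
Reactants: 16 1-(6-hydroxy-2,4-dimethoxy-3-methylphenyl)ethan-1-one
Product: 18 3-iodo-5,7-dimethoxy-6-methyl-4H-chromen-4-one, via enaminone 17 (not isolated)
Conditions: Me2NCH(OMe)2 (3 equiv), toluene, 95 °C; evaporate; I2 (1.5 equiv), CHCl3, rt
Reagents that add atoms: N,N-dimethylformamide dimethyl acetal, COC(OC)N(C)C; iodine, II
Why: Enaminone route to 3-iodochromones, in which the amide acetal condenses with the methyl ketone and iodine triggers α-iodination, ring closure by the only free phenol and loss of dimethylamine; this fixes O1 para to the C-methyl group and the methyl group on C6.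

Step 11
Reactants: 18 3-iodo-5,7-dimethoxy-6-methyl-4H-chromen-4-one
Product: 19 5,7-dihydroxy-3-iodo-6-methyl-4H-chromen-4-one
Conditions: BBr3 (5 equiv), CH2Cl2, −78 °C to rt; ice-water
Reagents that add atoms: none
Why: Lewis-acid cleavage of both aryl methyl ethers by BBr3 (the chelated 5-methoxy first) frees the C7 hydroxyl needed for ring E and the C5 hydroxyl of the target, and the pyranone and the vinylic iodide should tolerate the aprotic conditions.

Step 12
Reactants: 19 5,7-dihydroxy-3-iodo-6-methyl-4H-chromen-4-one; 20 3-methylbut-2-enal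
Product: 21 5-hydroxy-3-iodo-6,8,8-trimethyl-4H,8H-pyrano[2,3-f]chromen-4-one
Conditions: 20 (3 equiv), Ca(OH)2 (2 equiv), MeOH, rt
Reagents that add atoms: none
Why: Chromene annulation of a phenol with an enal, in which the C7 phenoxide attacks the aldehyde through C8, dehydration gives an ortho-quinone methide and oxa-6π-electrocyclization closes the 2,2-dimethylpyran; C8 is the only free ring carbon and the 7-OH the only hydroxyl beside it, so only the angular ring E can form, and the phenoxide deactivates C2 toward methoxide.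

Step 13
Reactants: 21 5-hydroxy-3-iodo-6,8,8-trimethyl-4H,8H-pyrano[2,3-f]chromen-4-one
Product: 22 5-hydroxy-6,8,8-trimethyl-3-[(trimethylsilyl)ethynyl]-4H,8H-pyrano[2,3-f]chromen-4-one
Conditions: Me3SiC≡CH (1.5 equiv), PdCl2(PPh3)2 (5 mol%), CuI (10 mol%), Et3N, THF, rt
Reagents that add atoms: ethynyltrimethylsilane, C#C[Si](C)(C)C
Why: Sonogashira coupling of the activated vinylic iodide of a 3-iodochromone with a silyl-capped acetylene, using a tertiary amine that does not open the pyranone.

Step 14
Reactants: 22 5-hydroxy-6,8,8-trimethyl-3-[(trimethylsilyl)ethynyl]-4H,8H-pyrano[2,3-f]chromen-4-one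
Product: 23 3-ethynyl-5-hydroxy-6,8,8-trimethyl-4H,8H-pyrano[2,3-f]chromen-4-one
Conditions: Bu4NF (1.1 equiv), AcOH (1.2 equiv), THF, 0 °C
Reagents that add atoms: none
Why: Fluoride-induced protodesilylation of the alkynylsilane, buffered with acetic acid so that no alkoxide is present to add to C2 of the alkynylchromone.

Step 15
Reactants: 12 chromium carbene complex of the glycal; 23 3-ethynyl-5-hydroxy-6,8,8-trimethyl-4H,8H-pyrano[2,3-f]chromen-4-one
Product: 25 3-[(3R,4S)-3,4-bis(TBSO)-5-hydroxy-2,2-dimethyl-8-[2-(trimethylsilyl)ethoxy]-3,4-dihydro-2H-chromen-6-yl]-5-hydroxy-6,8,8-trimethyl-4H,8H-pyrano[2,3-f]chromen-4-one, via tricarbonylchromium arene complex 24 (not isolated)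
Conditions: 12 (1.3 equiv), THF (0.05 M, degassed), 55 °C, Ar; then air, Et2O, rt
Reagents that add atoms: none
Why: Thermal loss of one CO from 12 lets the terminal alkyne of 23 insert into the Cr=C bond with its chromonyl-bearing carbon remote from the carbene carbon (C5'–C6'), CO insertion gives a chromium-bound dienylketene (C1'–C2'), its six-electron electrocyclization forms C2'–C3', and enolization gives the C2' phenol, first as the Cr(CO)3 complex 24 that air decomplexes. The closest known reaction type is the Dötz benzannulation of alkenyl(alkoxy)carbene chromium complexes with terminal alkynes, which includes carbenes made from 1-lithiated glycals and dihydropyrans. Ring B is the only ring closed, and it closes by thermal 6π-electrocyclization of the dienylketene followed by tautomerization to the arene. No stereocenter is created; C3''' and C4''' come unchanged from L-tartrate and lie outside the reacting π system. The step needs regiocontrol of alkyne insertion, which the steric difference between hydrogen and the chromonyl group of a terminal alkyne should secure (hydrogen at C6' beside the alkoxy carbon, chromonyl at C1' beside the CO-derived C2' hydroxyl), and it needs phenol formation to win over cyclopentannulation, which an alkenyl carbene with a β-hydrogen in THF at moderate temperature favours. Because the enol-ether carbon of the glycal becomes C4', the ring F oxygen, the C3'–C4' fusion, the C5' ether and the C2' hydroxyl all arrive in place at once.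

Step 16
Reactants: 25 2'-hydroxyisoflavone
Product: 26 coumaronochromone carrying the ring F diol as bis-TBS ether and the C5' oxygen as 2-(trimethylsilyl)ethyl ether
Conditions: DDQ (1.15 equiv), anhydrous 1,4-dioxane, Ar, rt
Reagents that add atoms: none
Why: Quinone-mediated dehydrogenative cyclization of a 2'-hydroxyisoflavone to a coumaronochromone, in which the C2' hydroxyl adds to C2 (oxa-Michael, five-membered ring) and DDQ removes two hydrogens to restore the C2=C3 bond; dry conditions, room temperature and a slight excess are meant to spare ring B and the benzylic C4''' silyl ether, and the stereocenters are untouched.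

Step 17
Reactants: 26 protected coumaronochromone
Product: 27 CNP0351839.1
Conditions: Bu4NF (6 equiv), THF, Ar, 0 °C to rt; then AcOH
Reagents that add atoms: none
Why: Fluoride cleaves both silyl ethers and triggers β-elimination of the 2-(trimethylsilyl)ethyl aryl ether (ethene and fluorosilane leave) in one non-acidic operation that spares the chromene and the acid-sensitive benzylic diol; both stereocenters are retained.

Compound list
1 | dimethyl L-tartrate, dimethyl (2R,3R)-2,3-dihydroxybutanedioate | COC(=O)[C@H](O)[C@@H](O)C(=O)OC | starting material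
2 | dimethyl (2R,3R)-2,3-bis(TBSO)butanedioate | COC(=O)[C@H](O[Si](C)(C)C(C)(C)C)[C@@H](O[Si](C)(C)C(C)(C)C)C(=O)OC | intermediate
3 | methyl (2R,3R)-2,3-bis(TBSO)-4-oxobutanoate | COC(=O)[C@H](O[Si](C)(C)C(C)(C)C)[C@@H](O[Si](C)(C)C(C)(C)C)C=O | intermediate
4 | methyl (2R,3S)-2,3-bis(TBSO)pent-4-ynoate | COC(=O)[C@H](O[Si](C)(C)C(C)(C)C)[C@@H](O[Si](C)(C)C(C)(C)C)C#C | intermediate
5 | (3R,4S)-3,4-bis(TBSO)-2-methylhex-5-yn-2-ol | CC(C)(O)[C@H](O[Si](C)(C)C(C)(C)C)[C@@H](O[Si](C)(C)C(C)(C)C)C#C | intermediate
6 | (3R,4S)-3,4-bis(TBSO)-2,2-dimethyl-3,4-dihydro-2H-pyran (5,5-dimethyl glycal of ring F) | C1=C[C@H](O[Si](C)(C)C(C)(C)C)[C@@H](O[Si](C)(C)C(C)(C)C)C(C)(C)O1 | intermediate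
7 | hexacarbonylchromium, Cr(CO)6 | [C-]#[O+].[C-]#[O+].[C-]#[O+].[C-]#[O+].[C-]#[O+].[C-]#[O+].[Cr] | starting material
8 | 6-lithio derivative of glycal 6 | [Li]C1=C[C@H](O[Si](C)(C)C(C)(C)C)[C@@H](O[Si](C)(C)C(C)(C)C)C(C)(C)O1 | intermediate (not isolated)
9 | lithium pentacarbonyl{[(3R,4S)-3,4-bis(TBSO)-2,2-dimethyl-3,4-dihydro-2H-pyran-6-yl]carbonyl}chromate | [Li+].[O-]C(=[Cr](=C=O)(=C=O)(=C=O)(=C=O)=C=O)C1=C[C@H](O[Si](C)(C)C(C)(C)C)[C@@H](O[Si](C)(C)C(C)(C)C)C(C)(C)O1 | intermediate (not isolated)
10 | tetramethylammonium salt of the same acyl chromate | C[N+](C)(C)C.[O-]C(=[Cr](=C=O)(=C=O)(=C=O)(=C=O)=C=O)C1=C[C@H](O[Si](C)(C)C(C)(C)C)[C@@H](O[Si](C)(C)C(C)(C)C)C(C)(C)O1 | intermediate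
11 | pentacarbonyl{acetoxy[(3R,4S)-3,4-bis(TBSO)-2,2-dimethyl-3,4-dihydro-2H-pyran-6-yl]methylidene}chromium | CC(=O)OC(=[Cr](=C=O)(=C=O)(=C=O)(=C=O)=C=O)C1=C[C@H](O[Si](C)(C)C(C)(C)C)[C@@H](O[Si](C)(C)C(C)(C)C)C(C)(C)O1 | intermediate (not isolated)
12 | pentacarbonyl{[(3R,4S)-3,4-bis(TBSO)-2,2-dimethyl-3,4-dihydro-2H-pyran-6-yl][2-(trimethylsilyl)ethoxy]methylidene}chromium | C[Si](C)(C)CCOC(=[Cr](=C=O)(=C=O)(=C=O)(=C=O)=C=O)C1=C[C@H](O[Si](C)(C)C(C)(C)C)[C@@H](O[Si](C)(C)C(C)(C)C)C(C)(C)O1 | intermediate
13 | 2,6-dimethoxytoluene (1,3-dimethoxy-2-methylbenzene) | COc1cccc(OC)c1C | starting material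
14 | 2-(3,5-dimethoxy-4-methylphenyl)-4,4,5,5-tetramethyl-1,3,2-dioxaborolane | COc1cc(B2OC(C)(C)C(C)(C)O2)cc(OC)c1C | intermediate (not isolated)
15 | 3,5-dimethoxy-4-methylphenol | COc1cc(O)cc(OC)c1C | intermediate
16 | 1-(6-hydroxy-2,4-dimethoxy-3-methylphenyl)ethan-1-one | CC(=O)c1c(O)cc(OC)c(C)c1OC | intermediate
17 | (E)-3-(dimethylamino)-1-(6-hydroxy-2,4-dimethoxy-3-methylphenyl)prop-2-en-1-one | CN(C)/C=C/C(=O)c1c(O)cc(OC)c(C)c1OC | intermediate (not isolated)
18 | 3-iodo-5,7-dimethoxy-6-methyl-4H-chromen-4-one | COc1cc2occ(I)c(=O)c2c(OC)c1C | intermediate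
19 | 5,7-dihydroxy-3-iodo-6-methyl-4H-chromen-4-one | Cc1c(O)cc2occ(I)c(=O)c2c1O | intermediate
20 | 3-methylbut-2-enal | CC(C)=CC=O | starting material
21 | 5-hydroxy-3-iodo-6,8,8-trimethyl-4H,8H-pyrano[2,3-f]chromen-4-one | Cc1c(O)c2c(=O)c(I)coc2c2C=CC(C)(C)Oc12 | intermediate
22 | 5-hydroxy-6,8,8-trimethyl-3-[(trimethylsilyl)ethynyl]-4H,8H-pyrano[2,3-f]chromen-4-one | C[Si](C)(C)C#Cc1coc2c3C=CC(C)(C)Oc3c(C)c(O)c2c1=O | intermediate
23 | 3-ethynyl-5-hydroxy-6,8,8-trimethyl-4H,8H-pyrano[2,3-f]chromen-4-one (rings A, C and E) | C#Cc1coc2c3C=CC(C)(C)Oc3c(C)c(O)c2c1=O | intermediate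
24 | Cr(CO)3 complex of 25, hexahapto-bound to ring B (π bond written as a dot) | O=c1c(-c2cc(OCC[Si](C)(C)C)c3OC(C)(C)[C@H](O[Si](C)(C)C(C)(C)C)[C@@H](O[Si](C)(C)C(C)(C)C)c3c2O)coc2c3C=CC(C)(C)Oc3c(C)c(O)c12.[Cr](=C=O)(=C=O)=C=O | intermediate (not isolated)
25 | 3-[(3R,4S)-3,4-bis(TBSO)-5-hydroxy-2,2-dimethyl-8-[2-(trimethylsilyl)ethoxy]-3,4-dihydro-2H-chromen-6-yl]-5-hydroxy-6,8,8-trimethyl-4H,8H-pyrano[2,3-f]chromen-4-one (2'-hydroxyisoflavone) | O=c1c(-c2cc(OCC[Si](C)(C)C)c3OC(C)(C)[C@H](O[Si](C)(C)C(C)(C)C)[C@@H](O[Si](C)(C)C(C)(C)C)c3c2O)coc2c3C=CC(C)(C)Oc3c(C)c(O)c12 | intermediate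
26 | target with (3'''R,4'''S)-bis-O-TBS ring F and 5'-O-[2-(trimethylsilyl)ethyl] ether | Cc1c2c(c3oc4oc5c6c(c(OCC[Si](C)(C)C)cc5c4c(=O)c3c1O)OC(C)(C)[C@H](O[Si](C)(C)C(C)(C)C)[C@H]6O[Si](C)(C)C(C)(C)C)C=CC(C)(C)O2 | intermediate
27 | CNP0351839.1, the (3'''R,4'''S)-coumaronochromone with 5-OH, 5'-OH, 6-methyl, ring E on O7/C8 and trans-diol ring F | Cc1c2c(c3oc4oc5c6c(c(O)cc5c4c(=O)c3c1O)OC(C)(C)[C@H](O)[C@H]6O)C=CC(C)(C)O2 | target

Total step count: 17. Longest linear sequence: 10 steps (steps 1–7, then 15–17; the chromone branch, steps 8–14 plus 15–17, is equally long).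

Steps most likely to fail

Step 15. The vinylcarbene formed after alkyne insertion may cyclize without taking up CO (cyclopentannulation), may be intercepted by the chromone enone or carbonyl, may take up a second alkyne, or the crowded carbene may decompose before it inserts. The fallback takes the chromone out of the benzannulation. It sets out from carbene 12, which is heated in THF at 55 °C with commercial 2-ethynyl-4,4,5,5-tetramethyl-1,3,2-dioxaborolane, a small terminal alkyne of a class known to benzannulate with the boron-bearing carbon ending beside the new hydroxyl. This should give, through the tricarbonylchromium complex of the boronic ester F1 and air decomplexation, (3R,4S)-3,4-bis(TBSO)-5-hydroxy-2,2-dimethyl-6-(4,4,5,5-tetramethyl-1,3,2-dioxaborolan-2-yl)-8-[2-(trimethylsilyl)ethoxy]-3,4-dihydro-2H-chromene F2. Suzuki–Miyaura coupling of this boronic ester with iodochromone 21 (Pd(PPh3)4, K3PO4, dioxane/H2O, 70 °C) then forms the C1'–C3 bond and comes back to the route at 25.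

Step 16. The electron-rich, para-dioxygenated ring B may be over-oxidized to a quinone with loss of the silylethyl group, or hydride may be abstracted from benzylic C4''' with loss of that stereocenter. The fallback sets out from 25 and activates the alkene, not the arene: Pd(OCOCF3)2 (10 mol%) with DMSO under O2 (1 atm) at 60 °C, a Wacker-type oxidative cyclization in which divalent palladium mediates attack of the C2' phenol on C2 and β-hydride elimination removes the C2 hydrogen. Ring B is never oxidized, no new compound lies on the way (F0), and the fallback comes back to the route at 26.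

Step 5. Addition of the hindered tertiary hydroxyl to the tungsten vinylidene may be slow, so that exo-cyclization, alkyne oligomerization or catalyst decay take over. The fallback sets out from alkynol 5 and builds the enol ether by dehydration. Hydroboration with dicyclohexylborane and oxidation with NaBO3·4H2O give the aldehyde, which closes onto the tertiary hydroxyl as the 2-deoxy lactol (4S,5R)-4,5-bis(TBSO)-6,6-dimethyloxan-2-ol F3 (anomeric mixture). MeSO2Cl and Et3N in CH2Cl2 (0 °C to reflux) convert it through the anomeric methanesulfonate F4 into the enol ether, and the fallback comes back to the route at glycal 6.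

Further compounds
F1 | step 15 | Cr(CO)3 complex of F2, hexahapto-bound to the arene (π bond written as a dot) | CC1(C)OB(OC1(C)C)c1cc(OCC[Si](C)(C)C)c2OC(C)(C)[C@H](O[Si](C)(C)C(C)(C)C)[C@@H](O[Si](C)(C)C(C)(C)C)c2c1O.[Cr](=C=O)(=C=O)=C=O
F2 | step 15 | (3R,4S)-3,4-bis(TBSO)-5-hydroxy-2,2-dimethyl-6-(4,4,5,5-tetramethyl-1,3,2-dioxaborolan-2-yl)-8-[2-(trimethylsilyl)ethoxy]-3,4-dihydro-2H-chromene | CC1(C)OB(OC1(C)C)c1cc(OCC[Si](C)(C)C)c2OC(C)(C)[C@H](O[Si](C)(C)C(C)(C)C)[C@@H](O[Si](C)(C)C(C)(C)C)c2c1O
F0 | step 16 | none | none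
F3 | step 5 | (4S,5R)-4,5-bis(TBSO)-6,6-dimethyloxan-2-ol | OC1C[C@H](O[Si](C)(C)C(C)(C)C)[C@@H](O[Si](C)(C)C(C)(C)C)C(C)(C)O1
F4 | step 5 | (4S,5R)-4,5-bis(TBSO)-6,6-dimethyloxan-2-yl methanesulfonate | CS(=O)(=O)OC1C[C@H](O[Si](C)(C)C(C)(C)C)[C@@H](O[Si](C)(C)C(C)(C)C)C(C)(C)O1
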